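Watch L.

the same everywhere: L 0.050 M

| flask | J | Z | remark | time |
|---|---|---|---|---|
| ochre | 5 mM | 0.34 mol% | run made earlier |  |
| teal | 5 mM | 0.75 mol% | run made earlier |  |
| flask | 5.00 mM | 0.5 mol% |  | 5.0 min |

| run | time / min | G / % | X / % | L / % |
|---|---|---|---|---|
| ochre | 0.333 | 36 | 19 | 42 |
| ochre | 0.500 | 44 | 27 | 28 |
| ochre | 0.667 | 46 | 27 | 18 |
| ochre | 1.00 | 54 | 31 | 7 |
| ochre | 1.50 | 57 | 32 | 1 |
| ochre | 2.50 | 60 | 33 | 1 |
| ochre | 4.00 | 55 | 31 | 0 |
| teal | 0.500 | 66 | 20 | 16 |
| teal | 1.00 | 70 | 23 | 0 |
| teal | 1.50 | 73 | 19 | 1 |
| teal | 2.50 | 71 | 23 | 0 |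
| teal | 3.00 | 72 | 19 | 0 |
| teal | 4.00 | 72 | 21 | 0 |

(scatter of a reading: 1.5 percentage points)

1. the state of affairs at 5.0 min: stopped, and by what, or still going (all of L has reacted / no working catalyst is left / it is still moving / forward and back rates have come level)
2. G at 5.0 min, in percent of the L charged
3. X at 5.0 min, in percent of the L charged

- what was read earlier has a scatter of 1.5 percentage points, one standard deviation
- the reaction counts as stopped when no species that holds the L changes by six tenths of a point or more over the second half of the time

**Turned round.** For this flask to be still moving at 5.0 min, L must lose 0.600 of a point or more between half time and the end. Suppose c_L falls from its charge as exp(-kt), with one constant k (pseudo-first-order). The L standing at half time must then be at least about that loss, so the lowest k that stops the flask, which I call the need, is the logarithm of the charge over that remainder, divided by half the time: 2.05 min⁻¹. At that k nearly all of the L standing at half time goes in the second half, so you can call the flask still moving when k lies under the need.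

**How far off.** The ochre run, with less Z than this flask, reads 7% L at 1.00 min, so k is about 2.66 min⁻¹. The teal run, with more Z, reads 16% at 0.500 min, so k is about 3.67 min⁻¹. Both readings stand above the need. I therefore reckon that this flask, between them in Z, stops, with roughly 0.129% L at half time if the ochre k is taken for it.

**The forecast.** It says all of L has reacted, with G at 65% and X at 27%: "There is no sign of the catalyst dying or of an equilibrium". My reckoning speaks of the stop, not of those amounts.

**The flask.** It gives all of L has reacted, with G at 65.9% and X at 27.6%.

    L + Z → Z + G (k = 183 L mol⁻¹ s⁻¹)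
    L → X (k = 0.0151 s⁻¹)
    2 Z ⇌ D (K = 920 L mol⁻¹, k = 137 L mol⁻¹ s⁻¹)
    L + J → E (k = 1.13 L mol⁻¹ s⁻¹)

This flask's L stands at 0.0420% at 2.50 min, a mean k of 3.11 min⁻¹, above the need of 2.05 min⁻¹. At 0.202 min this flask uses L 2.3 times as fast by the step to G as by the step to X. A neighbour charged with 0.013 M of L shows 0.0141% L at 5.00 min, a mean k of 1.77 min⁻¹, below the need.

All runs were generated by integration from invented constants; scatter was added.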